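Amounts came first. I counted everything in fractions of the E charged. Each L holds one G, each Q two, each D 3, so L + 2Q + 3D is the spend of G. Its ceiling is the budget, the G charged per E charged 1.50, which is the same in maple, alder and birch. G is the limiting reagent in these three flasks, since 1.50 is less than the 3 that a full conversion to D takes.

| flask | E | G | temperature | remark | time |
|---|---|---|---|---|---|
| grey | 0.15 M | 0.45 M | 55 °C | run made earlier |  |
| violet | 0.60 M | 0.45 M | 75 °C | run made earlier |  |
| ochre | 0.30 M | 0.90 M | 55 °C | run made earlier |  |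
| maple | 0.30 M | 0.450 M | 90 °C |  | 40 min |
| alder | 0.30 M | 0.450 M |  | at 90 °C until 12 min, from then on at 60 °C | 40 min |
| birch | 0.30 M | 0.450 M | 60 °C |  | 40 min |

| run | time / min | L / % | Q / % | D / % |
|---|---|---|---|---|
| grey | 12.0 | 25.6 | 4.0 | 3.0 |
| grey | 15.0 | 28.8 | 4.3 | 4.7 |
| grey | 30.0 | 34.6 | 6.3 | 16.6 |
| grey | 50.0 | 33.6 | 6.7 | 31.8 |
| grey | 80.0 | 28.3 | 5.7 | 48.5 |
| grey | 150 | 18.1 | 4.2 | 68.4 |
| violet | 4.00 | 25.2 | 4.4 | 4.5 |
| violet | 6.00 | 28.0 | 5.5 | 7.4 |
| violet | 10.0 | 29.0 | 6.2 | 9.3 |
| violet | 15.0 | 29.1 | 6.8 | 10.6 |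
| violet | 30.0 | 29.8 | 6.7 | 10.4 |
| violet | 50.0 | 29.8 | 7.4 | 10.7 |
| ochre | 12.0 | 33.9 | 5.6 | 11.3 |
| ochre | 30.0 | 31.5 | 6.5 | 37.6 |
| ochre | 60.0 | 22.5 | 4.9 | 61.3 |
| ochre | 80.0 | 17.8 | 4.2 | 69.9 |
| ochre | 150 | 10.7 | 2.7 | 83.8 |

(each reading ± 0.3 percentage points)



- the best flask by share of L in all that became L or Q or D; "all alike" if 1.5 percentage points covers them all (maple / alder / birch / all alike)
- share of L in all that became L or Q or D, maple
- share of L in all that became L or Q or D, alder
- share of L in all that became L or Q or D, birch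

I solved the two ends. At one end a flask has just begun, and its products are mostly L. Ochre's and grey's readings at 55 °C fall along one line:

| run, time | spend | share of L |
|---|---|---|
| ochre, 12.0 min | 0.790 | 66.7 % |
| grey, 30.0 min | 0.970 | 60.2 % |
| grey, 50.0 min | 1.42 | 46.6 % |
| ochre, 30.0 min | 1.57 | 41.7 % |

At the other end the whole budget is spent, and 1.50 lies between the last two rows. Both runs had a budget of 3.00, so reading their line at 1.50 assumes that the share follows the spend and not the charge. On that assumption, those two rows bracket my share for a full spend at 55 °C.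

I took heat to lower the line, though violet also differs from ochre in its charges. Violet at 50.0 min read a spend of 0.767, against its budget of 0.750, with a share of 62.2 %, lower than ochre's 66.7 %.

Violet's spend read 0.745 at 15.0 min, against 0.767 at 50.0 min. Maple and alder start hotter, so I put both at full budget, with equal shares below 46.6 %. I expected birch to fall short of its budget at 40 min, and so to stand higher on the line.

The forecast named birch, with 36 % for maple, 36.2 % for alder and 51.8 % for birch. On alder it said: “G is essentially gone by 12 min, so it matches maple.” My reckoning gave bounds and the forecast gave numbers. Its birch lies between my middle rows.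

Maple gave 35.7 %, alder 36.0 % and birch 51.9 %, so birch was best. Alder held 1.10 % of its own G at the change, at 12.0 min.

    E → J (k = 1.39 × 10⁻⁴ min⁻¹, Ea = 128 kJ mol⁻¹)
    G + Q → D + X (k = 0.616 M⁻¹ min⁻¹, Ea = 71.0 kJ mol⁻¹)
    G + L → Q + X (k = 0.135 M⁻¹ min⁻¹, Ea = 85.0 kJ mol⁻¹)
    E + G → L + X (k = 0.115 M⁻¹ min⁻¹, Ea = 74.0 kJ mol⁻¹)
    (constants at 60 °C)

A neighbour of alder, charged with 0.27 M of G, has a budget of 0.900. At 40.0 min its spend was 0.898, with 0.239 % of its own G left, and its share of L was 54.3 %.

All runs stem from a simulated flask with constants of no real substance; the scatter is artificial.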